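Cuts: the two C15–O–CO ester bonds between the units; in each albicane the ring bonds C4–C5 and C9–C10 (with a 3β-hydroxyl put back on C3); the three C11–O ether bonds; the C3–CH2 bond of each isocitrate (back to malate).
Enabling feature: each trans-decalin (stereocentres C4, C5, C9, C10; C8(12) exocyclic methylene; C11–O ether to an isocitrate; C15–O ester to the next isocitrate) is atom for atom a folded (E,E)-farnesyl ether oxygenated at C12, so the neopentyl C15 esters can be made as esters of an unhindered primary 2,3-epoxy alcohol before any ring exists.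
Forward: D-malic acid gives two 1-methyl malates that differ in the C4 ester (2-(trimethylsilyl)ethyl for units B and C, allyl for unit A); alkylation gives the isocitrate triesters (side-chain allyl for B and C, methyl for A); each is O-farnesylated, oxidised at C12 and epoxidised.
The open chain is then joined (ester C to B, then B to A); one titanium-mediated radical operation closes all six carbocycles (ring A before ring B in each unit); threefold C3 deoxygenation and a single global deallylation finish.
Stereochemistry: isocitrate C2 from D-malic acid, C3 from the anti Fráter–Seebach alkylation; the (10S) epoxide carbon from Sharpless epoxidation with L-(+)-diethyl tartrate becomes a 3β-carbinol that steers C4, C5, C9 and C10 through a chair–chair transition state of the E,E-diene and is then removed.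

Key step: step 19

Remark on the chemistry: drimane numbering is used for the decalins (C11 = CH2O on C9, C12 = exocyclic methylene carbon on C8, C15 = oxygenated 4α-CH2 on C4) and farnesyl numbering for the open chains (C1 = ether CH2, C12 = oxidised (E)-methyl). In the isocitrates the C1 carboxyl sits on the oxygen-bearing C2, the central carboxyl on C3 and the C5 carboxyl at the end of the CH2 arm. Unit A carries the isocitrate with the free central carboxyl, unit C the free C15 hydroxyl, and unit B lies between. The central carboxyl of unit A is carried as an allyl ester, so that one palladium-catalysed operation at the end releases it together with the side-chain allyl esters of units B and C and the allyl carbonate.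

Step 1
Reactants: 1 D-malic acid ((R)-2-hydroxybutanedioic acid)
Product: 2 [(4R)-2,2-dimethyl-5-oxo-1,3-dioxolan-4-yl]acetic acid
Conditions: 2,2-dimethoxypropane, p-TsOH·H2O (cat.), 25 °C
Reagents that add atoms: 2,2-dimethoxypropane, COC(C)(C)OC
Why: Acid-catalysed acetal exchange (dioxolanone formation) ties the C2 hydroxyl and the C1 carboxyl into the favoured five-membered ring, leaves the C4 carboxyl free and does not touch the stereocentre.

Step 2
Reactants: 2 [(4R)-2,2-dimethyl-5-oxo-1,3-dioxolan-4-yl]acetic acid
Product: 3 2-(trimethylsilyl)ethyl [(4R)-2,2-dimethyl-5-oxo-1,3-dioxolan-4-yl]acetate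
Conditions: 2-(trimethylsilyl)ethanol, DCC, DMAP (cat.), CH2Cl2, 0 to 25 °C
Reagents that add atoms: 2-(trimethylsilyl)ethanol, C[Si](C)(C)CCO
Why: Steglich esterification of the only free carboxyl with a primary alcohol, the dioxolanone being inert to the carbodiimide and to catalytic DMAP in the cold.

Step 3
Reactants: 3 2-(trimethylsilyl)ethyl [(4R)-2,2-dimethyl-5-oxo-1,3-dioxolan-4-yl]acetate
Product: 4 1-methyl 4-[2-(trimethylsilyl)ethyl] (R)-malate
Conditions: NaOMe (0.1 equiv), MeOH, −20 °C, short time; AcOH quench
Reagents that add atoms: methanol, CO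
Why: Base-catalysed methanolysis (transesterification) attacks the acylal-like lactone carbonyl, far more electrophilic than the primary alkyl ester, and should release acetone, the C1 methyl ester and the free secondary hydroxyl before the silylethyl ester can exchange.

Step 4
Reactants: 4 1-methyl 4-[2-(trimethylsilyl)ethyl] (R)-malate, 5 allyl bromoacetate
Product: 7 (2R,3S)-isocitrate triester for units B and C (C1 methyl ester; central 2-(trimethylsilyl)ethyl ester; C5 allyl ester; free 2-hydroxyl), via silylethyl ester dianion 6 (not isolated)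
Conditions: LiN(SiMe3)2 (2.1 equiv), THF, −78 °C; then 5, −78 to −50 °C; AcOH at −78 °C
Reagents that add atoms: none
Why: Fráter–Seebach alkylation, in which the lithium-chelated alkoxide enolate is attacked by the bromoacetate anti to the C2 oxygen substituent, sets C3 as S beside the (2R) centre from D-malic acid, and the cold acidic quench prevents lactonisation of the alkoxide onto the new ester.

Step 5
Reactants: 7 (2R,3S)-isocitrate triester for units B and C, 8 (2E,6E)-farnesyl bromide
Product: 9 2-O-[(2E,6E)-farnesyl] ether of 7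
Conditions: Ag2O, 4 Å molecular sieves, Et2O, 25 °C, dark
Reagents that add atoms: none
Why: Ag2O-promoted Williamson-type O-alkylation, in which silver assists loss of bromide from the primary allylic carbon while the hydroxyl attacks without a free alkoxide, so the triester should neither lactonise, epimerise nor eliminate and both E-alkenes are kept.

Step 6
Reactants: 9 2-O-[(2E,6E)-farnesyl] ether of 7
Product: 10 2-O-[(2E,6E,10E)-12-hydroxyfarnesyl] ether of 7
Conditions: SeO2 (cat.), t-BuOOH, salicylic acid (cat.), CH2Cl2, 0 to 25 °C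
Reagents that add atoms: tert-butyl hydroperoxide, CC(C)(C)OO (oxygen relayed by catalytic selenium dioxide, O=[Se]=O)
Why: Selenium dioxide allylic oxidation (ene reaction, then [2,3]-sigmatropic shift) is selective for the (E)-methyl of the terminal, most electron-rich trisubstituted alkene, the C2=C3 alkene being deactivated by its allylic oxygen, and gives the (E)-allylic alcohol.

Step 7
Reactants: 10 2-O-[(2E,6E,10E)-12-hydroxyfarnesyl] ether of 7
Product: 11 2-O-[(2E,6E,10S,11S)-10,11-epoxy-12-hydroxyfarnesyl] ether of 7 (repeating unit)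
Conditions: Ti(OiPr)4 (cat.), L-(+)-diethyl tartrate, t-BuOOH, 4 Å molecular sieves, CH2Cl2, −20 °C; aqueous tartaric acid work-up
Reagents that add atoms: tert-butyl hydroperoxide, CC(C)(C)OO
Why: Sharpless asymmetric epoxidation, in which the tetravalent titanium tartrate complex binds the allylic hydroxyl and delivers oxygen to one face of the only allylic-alcohol alkene, sets (10S,11S) by reagent control with L-(+)-diethyl tartrate and leaves the other alkenes alone.

Step 8
Reactants: 11 repeating unit epoxy alcohol
Product: 12 12-O-allyloxycarbonyl derivative of 11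
Conditions: allyl chloroformate, pyridine, CH2Cl2, 0 °C
Reagents that add atoms: allyl chloroformate, C=CCOC(=O)Cl
Why: Acylation of the unhindered primary hydroxyl with a chloroformate (carbonate formation) under pyridine is mild enough for the epoxide and the esters.

Step 9
Reactants: 12 12-O-allyloxycarbonyl derivative of 11
Product: 13 unit C acid (12 with the central carboxyl free)
Conditions: Bu4NF, AcOH, THF, 0 to 25 °C
Reagents that add atoms: none
Why: Fluoride-induced fragmentation of the 2-(trimethylsilyl)ethyl ester releases the central carboxylate with ethene and Me3SiF, and the AcOH buffer keeps the medium non-basic so that the methyl and allyl esters, the carbonate, the epoxide and both stereocentres are preserved.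

Step 10
Reactants: 11 repeating unit epoxy alcohol, 13 unit C acid
Product: 14 acyclic dimer silylethyl ester (central carboxyl of 13 esterified with the 12-hydroxyl of 11)
Conditions: EDC·HCl, DMAP (cat.), CH2Cl2, 0 °C
Reagents that add atoms: none
Why: Steglich esterification of the central carboxyl with the unhindered primary epoxy alcohol at 0 °C, where the low temperature and catalytic DMAP should avoid C3 epimerisation and β-elimination of the farnesyloxy group.

Step 11
Reactants: 14 acyclic dimer silylethyl ester
Product: 15 acyclic dimer acid (central carboxyl of the unit B isocitrate free)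
Conditions: Bu4NF, AcOH, THF, 0 to 25 °C
Reagents that add atoms: none
Why: Fluoride-induced fragmentation of the single 2-(trimethylsilyl)ethyl ester as in step 9, orthogonal to the allyl and methyl esters, the carbonate, the new inter-unit ester and both epoxides.

Step 12
Reactants: 2 [(4R)-2,2-dimethyl-5-oxo-1,3-dioxolan-4-yl]acetic acid
Product: 16 allyl [(4R)-2,2-dimethyl-5-oxo-1,3-dioxolan-4-yl]acetate
Conditions: allyl alcohol, DCC, DMAP (cat.), CH2Cl2, 0 to 25 °C
Reagents that add atoms: allyl alcohol, C=CCO
Why: Steglich esterification of the free carboxyl as in step 2, with allyl alcohol, so that the central carboxyl of unit A carries the same protecting group as the side chains of units B and C.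

Step 13
Reactants: 16 allyl [(4R)-2,2-dimethyl-5-oxo-1,3-dioxolan-4-yl]acetate
Product: 17 1-methyl 4-allyl (R)-malate
Conditions: NaOMe (0.1 equiv), MeOH, −20 °C, short time; AcOH quench
Reagents that add atoms: methanol, CO
Why: Base-catalysed methanolysis of the acylal-like lactone as in step 3, which should open the dioxolanone to the C1 methyl ester and the free hydroxyl with loss of acetone before the less electrophilic allyl ester can exchange.

Step 14
Reactants: 17 1-methyl 4-allyl (R)-malate, 18 methyl bromoacetate
Product: 20 (2R,3S)-isocitrate triester for unit A (C1 methyl ester; central allyl ester; C5 methyl ester; free 2-hydroxyl), via allyl ester dianion 19 (not isolated)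
Conditions: LiN(SiMe3)2 (2.1 equiv), THF, −78 °C; then 18, −78 to −50 °C; AcOH at −78 °C
Reagents that add atoms: none
Why: Fráter–Seebach anti alkylation of the lithium-chelated alkoxide enolate of the allyl malate with methyl bromoacetate sets C3 as S as in step 4, the enolate being kept far below the temperature at which an allyl ester enolate would rearrange.

Step 15
Reactants: 20 (2R,3S)-isocitrate triester for unit A, 8 (2E,6E)-farnesyl bromide
Product: 21 2-O-[(2E,6E)-farnesyl] ether of 20
Conditions: Ag2O, 4 Å molecular sieves, Et2O, 25 °C, dark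
Reagents that add atoms: none
Why: Ag2O-promoted Williamson-type O-alkylation as in step 5, on the analogue with a central allyl ester and a methyl side-chain ester.

Step 16
Reactants: 21 2-O-[(2E,6E)-farnesyl] ether of 20
Product: 22 2-O-[(2E,6E,10E)-12-hydroxyfarnesyl] ether of 20
Conditions: SeO2 (cat.), t-BuOOH, salicylic acid (cat.), CH2Cl2, 0 to 25 °C
Reagents that add atoms: tert-butyl hydroperoxide, CC(C)(C)OO (oxygen relayed by catalytic selenium dioxide, O=[Se]=O)
Why: Selenium dioxide allylic oxidation as in step 6, selective for the (E)-methyl of the terminal trisubstituted alkene, the monosubstituted alkene of the allyl ester being far less reactive in the ene step.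

Step 17
Reactants: 22 2-O-[(2E,6E,10E)-12-hydroxyfarnesyl] ether of 20
Product: 23 2-O-[(2E,6E,10S,11S)-10,11-epoxy-12-hydroxyfarnesyl] ether of 20 (unit A epoxy alcohol)
Conditions: Ti(OiPr)4 (cat.), L-(+)-diethyl tartrate, t-BuOOH, 4 Å molecular sieves, CH2Cl2, −20 °C; aqueous tartaric acid work-up
Reagents that add atoms: tert-butyl hydroperoxide, CC(C)(C)OO
Why: Sharpless asymmetric epoxidation as in step 7, with L-(+)-diethyl tartrate again setting (10S,11S) by reagent control.

Step 18
Reactants: 15 acyclic dimer acid, 23 unit A epoxy alcohol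
Product: 24 acyclic tris(epoxyfarnesyl isocitrate) trimer C–B–A (unit A central carboxyl as allyl ester; side chains of units B and C as allyl esters; unit C 12-O-allyloxycarbonyl)
Conditions: EDC·HCl, DMAP (cat.), CH2Cl2, 0 °C
Reagents that add atoms: none
Why: Steglich esterification as in step 10 joins the central carboxyl of the unit B isocitrate to the primary epoxy alcohol of unit A under neutral conditions that leave the three epoxides and the allylic ethers untouched.

Step 19
Reactants: 24 acyclic tris(epoxyfarnesyl isocitrate) trimer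
Product: 25 tris(3β-hydroxyalbic-8(12)-ene) trimer, protected as in 24 (each decalin 4α-CH2O; 4β-CH3; 5α-H; 9α-H; 10β-CH3)
Conditions: Cp2TiCl2 (7.5 equiv), Mn dust (excess), degassed THF, 25 °C, Cp2TiCl kept dilute (about 0.01 M); 24 added slowly; cold dilute aqueous HCl work-up
Reagents that add atoms: none
Why: Proposed new method: Cp2TiCl, a trivalent titanium single-electron donor, should open each of the three epoxides homolytically at the more substituted carbon to give a tertiary β-titanoxy radical at farnesyl C11, and the closest known reaction type is the titanocene-mediated radical bicyclisation of (10S)-10,11-epoxyfarnesyl esters to 3β-hydroxyalbicanyl esters, here extended to three cascades in one molecule on epoxides whose radical carbon bears an acyloxymethyl or carbonate-bearing methyl group and whose chain ends in the isocitrate ether. Ring A of each unit closes 6-endo-trig by addition of this radical to the C6=C7 alkene (drimane bond C4–C5) and ring B closes 6-endo-trig by addition of the resulting tertiary C7 radical to the C2=C3 alkene (drimane bond C9–C10). The last tertiary radical is captured by a second Cp2TiCl and the alkyltitanium loses a β-hydrogen from the methyl group, which leaves the C8(12) methylene, and aqueous acid frees the three carbinols. The (10S) C–O carbon is not touched and becomes the equatorial 3β-carbinol of a chair–chair transition state, which with the two E-alkenes sets C5 (α-H), C10 (β-methyl) and C9 (α-H, β-CH2O). C4 is set at the planar radical, where the larger oxygenated CH2 group should take the pseudo-equatorial 4α position, away from the C7 methyl that becomes the axial C10 methyl. The step needs epoxide opening without reduction of the nine esters and the carbonate or ionisation of the allylic C1 ether (secured by the neutral, mild, oxophilic reductant), ring closure faster than capture of the first radical by titanium with β-loss of carboxylate (secured by the hindered tertiary radical and dilute Cp2TiCl), and independent behaviour of the three units (secured by the flexible isocitrate spacers between them).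

Step 20
Reactants: 25 tris(3β-hydroxyalbicene) trimer
Product: 26 tris(3-O-phenoxythiocarbonyl) derivative of 25
Conditions: PhOC(S)Cl, pyridine, DMAP, CH2Cl2, 25 °C
Reagents that add atoms: O-phenyl chlorothionoformate, S=C(Cl)Oc1ccccc1
Why: Thioacylation of the three equatorial 3β-carbinols, the only free hydroxyls, with a chlorothionoformate under DMAP catalysis (first stage of the Barton–McCombie deoxygenation) uses conditions that leave the esters and the carbonate intact.

Step 21
Reactants: 26 tris(3-O-phenoxythiocarbonyl) derivative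
Product: 27 protected target (three albic-8(12)-ene units without C3 oxygen; protecting groups as in 24)
Conditions: Bu3SnH, AIBN (cat.), toluene, 90 °C
Reagents that add atoms: none
Why: Barton–McCombie radical deoxygenation, in which the tin radical adds to each C=S and the secondary C3 radical formed by β-scission takes hydrogen from Bu3SnH, removes the auxiliary C3 stereocentre while C4, C5, C9 and C10 are untouched and the isolated alkenes and allyl esters are normally spectators.

Step 22
Reactants: 27 protected target
Product: 28 target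
Conditions: Pd(PPh3)4 (cat.), morpholine, THF, 25 °C; dilute aqueous KHSO4 work-up
Reagents that add atoms: none
Why: Tsuji–Trost-type deallylation, in which zerovalent palladium ionises the three allyl esters and the allyl carbonate to π-allyl complexes that morpholine traps (the carbonate losing CO2), frees the central carboxyl of unit A, the two side-chain carboxyls of units B and C and the C15 hydroxyl of unit C in one operation without touching methyl esters, inter-unit esters, homoallylic ethers or exocyclic alkenes.

Compound list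
1 | D-malic acid, (R)-2-hydroxybutanedioic acid | O[C@@H](C(=O)O)CC(=O)O | starting material
2 | [(4R)-2,2-dimethyl-5-oxo-1,3-dioxolan-4-yl]acetic acid | CC1(C)O[C@H](CC(=O)O)C(=O)O1 | intermediate
3 | 2-(trimethylsilyl)ethyl [(4R)-2,2-dimethyl-5-oxo-1,3-dioxolan-4-yl]acetate | CC1(C)O[C@H](CC(=O)OCC[Si](C)(C)C)C(=O)O1 | intermediate
4 | 1-methyl 4-[2-(trimethylsilyl)ethyl] (R)-malate | O[C@@H](C(=O)OC)CC(=O)OCC[Si](C)(C)C | intermediate
5 | allyl bromoacetate | BrCC(=O)OCC=C | starting material
6 | dilithium alkoxide enolate of 4 (chelated, enolate oxygen cis to C2) | [Li+].[Li+].[O-][C@@H](C(=O)OC)/C=C(\[O-])OCC[Si](C)(C)C | intermediate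
7 | (2R,3S)-isocitrate triester for units B and C: C1 methyl, central 2-(trimethylsilyl)ethyl, C5 allyl, 2-hydroxyl free | C[Si](C)(C)CCOC(=O)[C@@H](CC(=O)OCC=C)[C@@H](O)C(=O)OC | intermediate
8 | (2E,6E)-farnesyl bromide | BrC/C=C(\C)CC/C=C(\C)CCC=C(C)C | starting material
9 | 2-O-[(2E,6E)-farnesyl] ether of 7 | C[Si](C)(C)CCOC(=O)[C@@H](CC(=O)OCC=C)[C@@H](OC/C=C(\C)CC/C=C(\C)CCC=C(C)C)C(=O)OC | intermediate
10 | 2-O-[(2E,6E,10E)-12-hydroxyfarnesyl] ether of 7 | C[Si](C)(C)CCOC(=O)[C@@H](CC(=O)OCC=C)[C@@H](OC/C=C(\C)CC/C=C(\C)CC/C=C(\C)CO)C(=O)OC | intermediate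
11 | repeating unit, 2-O-[(2E,6E,10S,11S)-10,11-epoxy-12-hydroxyfarnesyl] ether of 7 | C[Si](C)(C)CCOC(=O)[C@@H](CC(=O)OCC=C)[C@@H](OC/C=C(\C)CC/C=C(\C)CC[C@@H]1O[C@@]1(C)CO)C(=O)OC | intermediate
12 | 12-O-allyloxycarbonyl derivative of 11 | C[Si](C)(C)CCOC(=O)[C@@H](CC(=O)OCC=C)[C@@H](OC/C=C(\C)CC/C=C(\C)CC[C@@H]1O[C@@]1(C)COC(=O)OCC=C)C(=O)OC | intermediate
13 | unit C acid: 12 with the central carboxyl free | OC(=O)[C@@H](CC(=O)OCC=C)[C@@H](OC/C=C(\C)CC/C=C(\C)CC[C@@H]1O[C@@]1(C)COC(=O)OCC=C)C(=O)OC | intermediate
14 | acyclic dimer silylethyl ester: central carboxyl of 13 esterified with the 12-hydroxyl of 11 | C[Si](C)(C)CCOC(=O)[C@@H](CC(=O)OCC=C)[C@@H](OC/C=C(\C)CC/C=C(\C)CC[C@@H]1O[C@@]1(C)COC(=O)[C@@H](CC(=O)OCC=C)[C@@H](OC/C=C(\C)CC/C=C(\C)CC[C@@H]2O[C@@]2(C)COC(=O)OCC=C)C(=O)OC)C(=O)OC | intermediate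
15 | acyclic dimer acid: 14 with the central carboxyl of the unit B isocitrate free | OC(=O)[C@@H](CC(=O)OCC=C)[C@@H](OC/C=C(\C)CC/C=C(\C)CC[C@@H]1O[C@@]1(C)COC(=O)[C@@H](CC(=O)OCC=C)[C@@H](OC/C=C(\C)CC/C=C(\C)CC[C@@H]2O[C@@]2(C)COC(=O)OCC=C)C(=O)OC)C(=O)OC | intermediate
16 | allyl [(4R)-2,2-dimethyl-5-oxo-1,3-dioxolan-4-yl]acetate | CC1(C)O[C@H](CC(=O)OCC=C)C(=O)O1 | intermediate
17 | 1-methyl 4-allyl (R)-malate | O[C@@H](C(=O)OC)CC(=O)OCC=C | intermediate
18 | methyl bromoacetate | BrCC(=O)OC | starting material
19 | dilithium alkoxide enolate of 17 (chelated, enolate oxygen cis to C2) | [Li+].[Li+].[O-][C@@H](C(=O)OC)/C=C(\[O-])OCC=C | intermediate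
20 | (2R,3S)-isocitrate triester for unit A: C1 methyl, central allyl, C5 methyl, 2-hydroxyl free | C=CCOC(=O)[C@@H](CC(=O)OC)[C@@H](O)C(=O)OC | intermediate
21 | 2-O-[(2E,6E)-farnesyl] ether of 20 | C=CCOC(=O)[C@@H](CC(=O)OC)[C@@H](OC/C=C(\C)CC/C=C(\C)CCC=C(C)C)C(=O)OC | intermediate
22 | 2-O-[(2E,6E,10E)-12-hydroxyfarnesyl] ether of 20 | C=CCOC(=O)[C@@H](CC(=O)OC)[C@@H](OC/C=C(\C)CC/C=C(\C)CC/C=C(\C)CO)C(=O)OC | intermediate
23 | unit A epoxy alcohol, 2-O-[(2E,6E,10S,11S)-10,11-epoxy-12-hydroxyfarnesyl] ether of 20 | C=CCOC(=O)[C@@H](CC(=O)OC)[C@@H](OC/C=C(\C)CC/C=C(\C)CC[C@@H]1O[C@@]1(C)CO)C(=O)OC | intermediate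
24 | acyclic tris(epoxyfarnesyl isocitrate) trimer C–B–A | C=CCOC(=O)[C@@H](CC(=O)OC)[C@@H](OC/C=C(\C)CC/C=C(\C)CC[C@@H]1O[C@@]1(C)COC(=O)[C@@H](CC(=O)OCC=C)[C@@H](OC/C=C(\C)CC/C=C(\C)CC[C@@H]2O[C@@]2(C)COC(=O)[C@@H](CC(=O)OCC=C)[C@@H](OC/C=C(\C)CC/C=C(\C)CC[C@@H]3O[C@@]3(C)COC(=O)OCC=C)C(=O)OC)C(=O)OC)C(=O)OC | intermediate
25 | tris(3β-hydroxyalbic-8(12)-ene) trimer, protecting groups as in 24 | C=C1CC[C@H]2[C@](C)(COC(=O)[C@@H](CC(=O)OCC=C)[C@@H](OC[C@H]3C(=C)CC[C@H]4[C@](C)(COC(=O)[C@@H](CC(=O)OCC=C)[C@@H](OC[C@H]5C(=C)CC[C@H]6[C@](C)(COC(=O)OCC=C)[C@@H](O)CC[C@]56C)C(=O)OC)[C@@H](O)CC[C@]34C)C(=O)OC)[C@@H](O)CC[C@]2(C)[C@H]1CO[C@@H](C(=O)OC)[C@H](CC(=O)OC)C(=O)OCC=C | intermediate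
26 | tris(3-O-phenoxythiocarbonyl) derivative of 25 | C=C1CC[C@H]2[C@](C)(COC(=O)[C@@H](CC(=O)OCC=C)[C@@H](OC[C@H]3C(=C)CC[C@H]4[C@](C)(COC(=O)[C@@H](CC(=O)OCC=C)[C@@H](OC[C@H]5C(=C)CC[C@H]6[C@](C)(COC(=O)OCC=C)[C@@H](OC(=S)Oc7ccccc7)CC[C@]56C)C(=O)OC)[C@@H](OC(=S)Oc7ccccc7)CC[C@]34C)C(=O)OC)[C@@H](OC(=S)Oc7ccccc7)CC[C@]2(C)[C@H]1CO[C@@H](C(=O)OC)[C@H](CC(=O)OC)C(=O)OCC=C | intermediate
27 | protected target (no C3 oxygen; three allyl esters, one allyl carbonate) | C=C1CC[C@H]2[C@](C)(COC(=O)[C@@H](CC(=O)OCC=C)[C@@H](OC[C@H]3C(=C)CC[C@H]4[C@](C)(COC(=O)[C@@H](CC(=O)OCC=C)[C@@H](OC[C@H]5C(=C)CC[C@H]6[C@](C)(COC(=O)OCC=C)CCC[C@]56C)C(=O)OC)CCC[C@]34C)C(=O)OC)CCC[C@]2(C)[C@H]1CO[C@@H](C(=O)OC)[C@H](CC(=O)OC)C(=O)OCC=C | intermediate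
28 | target | C=C1CC[C@H]2[C@](C)(COC(=O)[C@@H](CC(=O)O)[C@@H](OC[C@H]3C(=C)CC[C@H]4[C@](C)(COC(=O)[C@@H](CC(=O)O)[C@@H](OC[C@H]5C(=C)CC[C@H]6[C@](C)(CO)CCC[C@]56C)C(=O)OC)CCC[C@]34C)C(=O)OC)CCC[C@]2(C)[C@H]1CO[C@@H](C(=O)OC)[C@H](CC(=O)OC)C(=O)O | target

Total step count: 22. Longest linear sequence: 16 steps (steps 1 to 11, then 18 to 22).

Steps most likely to fail

Step 19. The first tertiary radical sits next to an acyloxymethyl group. It may be captured by titanium before it cyclises and then expel the carboxylate, which cuts the chain at an inter-unit ester, or it may suffer a 1,2-acyloxy shift. One of the three cascades may also stop after ring A, and the face selectivity at C4 may be incomplete; each loss is multiplied over three units. The fallback closes the rings first and makes the esters afterwards, with known chemistry; it sets out from epoxy alcohols 11 and 23 and comes back to the route at 25. The primary hydroxyls are silylated (Et3SiCl, imidazole) to the triethylsilyl ether F1 (from 11) and the triethylsilyl ether F4 (from 23). Each then has a single epoxide and a silyloxymethyl in place of the acyloxymethyl group, and undergoes the established single Cp2TiCl bicyclisation of a 10,11-epoxyfarnesyl derivative. This gives the 3β-hydroxy-15-silyloxyalbicanyl isocitrate F2 (allyl side chain, silylethyl central ester) and the 3β-hydroxy-15-silyloxyalbicanyl isocitrate F5 (methyl side chain, allyl central ester). AcOH/THF/H2O removes the silyl groups to give the 3β,15-diol F3 and the 3β,15-diol F6. Part of F3 is converted with allyl chloroformate and pyridine, at the primary hydroxyl, into the unit C carbonate F7, and then with Bu4NF/AcOH into the unit C decalin acid F8. Yamaguchi esterification (2,4,6-trichlorobenzoyl chloride, Et3N, DMAP) of F8 with the primary 15-hydroxyl of F3 gives the decalin dimer silylethyl ester F9, and fluoride gives the decalin dimer acid F10. A second Yamaguchi esterification of F10 with F6 gives 25. The price is that the inter-unit esters are then made at neopentyl hydroxyls beside free 3β-carbinols.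

Step 20. The three 3β-carbinols are each flanked by the quaternary C4 and may be thioacylated incompletely, giving mixtures of partly derivatised trimers; forcing with more base or heat endangers the epimerisable, elimination-prone isocitrate centres. The fallback removes the oxygen through the ketone; it sets out from 25 and comes back at 27, bypassing 26. Dess–Martin periodinane gives the tris(3-ketone) F11, p-toluenesulfonylhydrazide with catalytic AcOH gives the tris(tosylhydrazone) F12, and catecholborane followed by NaOAc·3H2O (Caglioti-type hydrazone reduction) gives 27.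

Step 10 (and its repeat, step 18). Activation of the central carboxyl, which is α-branched and carries the farnesyloxy group in the β position, may lead to C3 epimerisation or to E1cB loss of the ether oxygen. The fallback activates the alcohol and not the acid. Mitsunobu esterification (PPh3, diisopropyl azodicarboxylate, THF, 0 °C) sets out from 11 and 13 and gives 14 directly, and likewise gives 24 from 15 and 23. The carboxylate then acts only as a nucleophile; this fallback makes no compound outside the list (entry F0).

Further compounds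
F1 | step 19 | 12-O-triethylsilyl ether of 11 | C[Si](C)(C)CCOC(=O)[C@@H](CC(=O)OCC=C)[C@@H](OC/C=C(\C)CC/C=C(\C)CC[C@@H]1O[C@@]1(C)CO[Si](CC)(CC)CC)C(=O)OC
F2 | step 19 | 3β-hydroxy-15-(triethylsilyloxy)albic-8(12)-en-11-yl ether of the isocitrate triester with allyl side chain and silylethyl central ester | C=C1CC[C@H]2[C@](C)(CO[Si](CC)(CC)CC)[C@@H](O)CC[C@]2(C)[C@H]1CO[C@@H](C(=O)OC)[C@H](CC(=O)OCC=C)C(=O)OCC[Si](C)(C)C
F3 | step 19 | 3β,15-dihydroxyalbic-8(12)-en-11-yl ether of the isocitrate triester with allyl side chain and silylethyl central ester | C=C1CC[C@H]2[C@](C)(CO)[C@@H](O)CC[C@]2(C)[C@H]1CO[C@@H](C(=O)OC)[C@H](CC(=O)OCC=C)C(=O)OCC[Si](C)(C)C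
F4 | step 19 | 12-O-triethylsilyl ether of 23 | C=CCOC(=O)[C@@H](CC(=O)OC)[C@@H](OC/C=C(\C)CC/C=C(\C)CC[C@@H]1O[C@@]1(C)CO[Si](CC)(CC)CC)C(=O)OC
F5 | step 19 | 3β-hydroxy-15-(triethylsilyloxy)albic-8(12)-en-11-yl ether of the isocitrate triester with methyl side chain and allyl central ester | C=C1CC[C@H]2[C@](C)(CO[Si](CC)(CC)CC)[C@@H](O)CC[C@]2(C)[C@H]1CO[C@@H](C(=O)OC)[C@H](CC(=O)OC)C(=O)OCC=C
F6 | step 19 | 3β,15-dihydroxyalbic-8(12)-en-11-yl ether of the isocitrate triester with methyl side chain and allyl central ester | C=C1CC[C@H]2[C@](C)(CO)[C@@H](O)CC[C@]2(C)[C@H]1CO[C@@H](C(=O)OC)[C@H](CC(=O)OC)C(=O)OCC=C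
F7 | step 19 | unit C carbonate, 15-O-allyloxycarbonyl derivative of F3 | C=C1CC[C@H]2[C@](C)(COC(=O)OCC=C)[C@@H](O)CC[C@]2(C)[C@H]1CO[C@@H](C(=O)OC)[C@H](CC(=O)OCC=C)C(=O)OCC[Si](C)(C)C
F8 | step 19 | unit C decalin acid, F7 with the central carboxyl free | C=C1CC[C@H]2[C@](C)(COC(=O)OCC=C)[C@@H](O)CC[C@]2(C)[C@H]1CO[C@@H](C(=O)OC)[C@H](CC(=O)OCC=C)C(=O)O
F9 | step 19 | decalin dimer silylethyl ester, 15-O-ester of F3 with F8 | C=C1CC[C@H]2[C@](C)(COC(=O)[C@@H](CC(=O)OCC=C)[C@@H](OC[C@H]3C(=C)CC[C@H]4[C@](C)(COC(=O)OCC=C)[C@@H](O)CC[C@]34C)C(=O)OC)[C@@H](O)CC[C@]2(C)[C@H]1CO[C@@H](C(=O)OC)[C@H](CC(=O)OCC=C)C(=O)OCC[Si](C)(C)C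
F10 | step 19 | decalin dimer acid, F9 with the central carboxyl of the unit B isocitrate free | C=C1CC[C@H]2[C@](C)(COC(=O)[C@@H](CC(=O)OCC=C)[C@@H](OC[C@H]3C(=C)CC[C@H]4[C@](C)(COC(=O)OCC=C)[C@@H](O)CC[C@]34C)C(=O)OC)[C@@H](O)CC[C@]2(C)[C@H]1CO[C@@H](C(=O)OC)[C@H](CC(=O)OCC=C)C(=O)O
F11 | step 20 | tris(3-ketone) from 25 | C=C1CC[C@H]2[C@](C)(COC(=O)[C@@H](CC(=O)OCC=C)[C@@H](OC[C@H]3C(=C)CC[C@H]4[C@](C)(COC(=O)[C@@H](CC(=O)OCC=C)[C@@H](OC[C@H]5C(=C)CC[C@H]6[C@](C)(COC(=O)OCC=C)C(=O)CC[C@]56C)C(=O)OC)C(=O)CC[C@]34C)C(=O)OC)C(=O)CC[C@]2(C)[C@H]1CO[C@@H](C(=O)OC)[C@H](CC(=O)OC)C(=O)OCC=C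
F12 | step 20 | tris(tosylhydrazone) of F11 | C=C1CC[C@H]2[C@](C)(COC(=O)[C@@H](CC(=O)OCC=C)[C@@H](OC[C@H]3C(=C)CC[C@H]4[C@](C)(COC(=O)[C@@H](CC(=O)OCC=C)[C@@H](OC[C@H]5C(=C)CC[C@H]6[C@](C)(COC(=O)OCC=C)C(=NNS(=O)(=O)c7ccc(C)cc7)CC[C@]56C)C(=O)OC)C(=NNS(=O)(=O)c7ccc(C)cc7)CC[C@]34C)C(=O)OC)C(=NNS(=O)(=O)c7ccc(C)cc7)CC[C@]2(C)[C@H]1CO[C@@H](C(=O)OC)[C@H](CC(=O)OC)C(=O)OCC=C
F0 | step 10 | none | none
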